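**Retrosynthetic overview**

1. Locants are those of the target, a tricyclo[5.3.1.0^{1,5}]undecane: ring A = C1–C5–C6–C7–C11 (C11 is the ketone bridge), ring B = C1–C2–C3–C4–C5, ring C = C1–C10–C9–C8–C7–C11. Last disconnection: 13 from cyclopentene 12 by hydrogenation of C2=C3 on the ring-B face away from C11, which sets C3.
2. Key disconnections C1–C2 and C3–C4 (with C1–C5): 12 from the monocyclic propargyl enol ether 9 in one operation. A [3,3] shift from the oxygen on C11 to C1 makes C1–C2; a copper-catalysed atom-transfer radical bicyclisation then makes C1–C5 and C4–C3. Ring C is the former aromatic ring, ring A forms next, ring B last.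
3. Enabling feature: C1 is the ring-C carbon between the C10 and C11 carbonyls. As the end of the enol ether O–C11=C1 it accepts C2; its chlorine then sits between two carbonyls and gives a radical lying 1,5 to C5 (prenyl on C7), and the C4 radical lies 1,5 to C3 (central allene carbon).
4. 9 from chlorophenol 5 by enantioselective dearomative C-prenylation at C7 (the one stereocentre set by catalysis; C1, C5 and C3 are relayed from it) and O-propargylation. The chlorine first blocks C1, then triggers the radical phase, and finally leaves from the carbinol carbon.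
5. 5 from 2-methylphloroglucinol and (R)-2-methylbutanoic acid (bought side-chain stereocentre) by Friedel–Crafts acylation and ring chlorination.

Key step: step 5

Remark: the enolised β-triketones are written as one tautomer each, and the side-chain centre of the given SMILES is (R), so (R)-2-methylbutanoic acid is the bought acid.

**Route**

Step 1
Reactants: 1 2-methylbenzene-1,3,5-triol (2-methylphloroglucinol); 2 (2R)-2-methylbutanoic acid
Product: 4 (2R)-2-methyl-1-(2,4,6-trihydroxy-3-methylphenyl)butan-1-one, via (2R)-2-methylbutanoyl chloride 3 (not isolated)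
Conditions: 2, (COCl)2, DMF (cat.), CH2Cl2, 0 °C to rt; then 1, AlCl3, CH2Cl2/PhNO2, 0 °C to rt; aq. HCl
Reagents that add atoms: none
Why: Friedel–Crafts C-acylation of the strongly activated triol at one of its two equivalent free ring carbons by the acid chloride made in situ, run cold so that the bought α-stereocentre is not enolised.

Step 2
Reactants: 4 (2R)-2-methyl-1-(2,4,6-trihydroxy-3-methylphenyl)butan-1-one
Product: 5 (2R)-1-(3-chloro-2,4,6-trihydroxy-5-methylphenyl)-2-methylbutan-1-one
Conditions: NCS, MeCN, 0 °C
Reagents that add atoms: N-chlorosuccinimide, ClN1C(=O)CCC1=O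
Why: Electrophilic aromatic chlorination at the only unsubstituted ring carbon (the future C1), which blocks this position in step 3 and installs the later radical trigger.

Step 3
Reactants: 5 (2R)-1-(3-chloro-2,4,6-trihydroxy-5-methylphenyl)-2-methylbutan-1-one; 6 3-methylbut-2-en-1-yl acetate (prenyl acetate)
Product: 7 (6R)-4-chloro-3,5-dihydroxy-6-methyl-6-(3-methylbut-2-en-1-yl)-2-[(2R)-2-methylbutanoyl]cyclohexa-2,4-dien-1-one
Conditions: Pd2(dba)3·CHCl3 (2.5 mol %), (1S,2S)-N,N′-bis[2-(diphenylphosphino)benzoyl]cyclohexane-1,2-diamine (7.5 mol %), Et3N, THF, 0 °C to rt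
Reagents that add atoms: none
Why: Tsuji–Trost allylic alkylation with dearomatisation: the π-prenyl complex of zerovalent palladium should be attacked at its unsubstituted end by the methyl-bearing ring carbon (the acyl- and chlorine-bearing carbons are less nucleophilic and O-allylation is reversible under the catalyst), while the chiral diphosphine differentiates the two faces of the planar nucleophile to set the quaternary centre C7, the ligand antipode being taken should the sense of induction prove opposite.

Step 4
Reactants: 7 (6R)-4-chloro-3,5-dihydroxy-6-methyl-6-(3-methylbut-2-en-1-yl)-2-[(2R)-2-methylbutanoyl]cyclohexa-2,4-dien-1-one; 8 3-chloro-3-methylbut-1-yne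
Product: 9 (6R)-4-chloro-3-hydroxy-6-methyl-6-(3-methylbut-2-en-1-yl)-2-[(2R)-2-methylbutanoyl]-5-[(2-methylbut-3-yn-2-yl)oxy]cyclohexa-2,4-dien-1-one
Conditions: K2CO3, KI (cat.), CuI (cat.), acetone, 40 °C
Reagents that add atoms: none
Why: Copper-catalysed propargylic etherification (copper acetylide/allenylidene, attack at the tertiary carbon) at the only hydroxyl not held in the hydrogen bond to the acyl carbonyl, that is the one on the future C11, between the chlorinated carbon C1 and the quaternary carbon C7.

Step 5
Reactants: 9 (6R)-4-chloro-3-hydroxy-6-methyl-6-(3-methylbut-2-en-1-yl)-2-[(2R)-2-methylbutanoyl]-5-[(2-methylbut-3-yn-2-yl)oxy]cyclohexa-2,4-dien-1-one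
Product: 12 (1S,5S,7S)-8-hydroxy-3-(2-hydroxypropan-2-yl)-4,4,7-trimethyl-9-[(2R)-2-methylbutanoyl]tricyclo[5.3.1.0^{1,5}]undeca-2,8-diene-10,11-dione, via allenyl chlorodione 10 (not isolated), via tricyclic allylic chloride 11 (not isolated)
Conditions: CuCl (10 mol %), 2,2′-bipyridine (10 mol %), degassed PhCl, 100 °C; then H2O/acetone, NaHCO3, rt
Reagents that add atoms: water, O
Why: Proposed new method: heating 9 should trigger the [3,3] propargyl Claisen shift of the O–C11=C1 enol ether, which bonds C2 to C1 and turns the inert vinylic chlorine of 9 into a tertiary C–Cl flanked by the C10 and C11 carbonyls in 10, so that the CuCl/2,2′-bipyridine catalyst can start the radical phase only after the sigmatropic phase. Chlorine abstraction by monovalent copper gives the C1 radical, which closes ring A by 5-exo-trig attack on C5 of the prenyl group; the tertiary C4 radical then closes ring B by attack on the central allene carbon C3 through the π bond lying in the plane of the forming ring (exo with respect to C3=C(CH3)2), and the resulting allyl radical takes chlorine back from the divalent copper chloride complex at its tertiary end to give 11, whose allylic chloride is exchanged for hydroxyl on mild solvolysis. The closest known reaction types are the thermal propargyl Claisen rearrangement of propargyl vinyl ethers to allenyl carbonyl compounds, the copper-catalysed atom-transfer radical cyclisation of α-chloro-1,3-dicarbonyl compounds and the Mn(OAc)3-mediated oxidative radical bicyclisation of diprenylated acylphloroglucinols; their union in one operation, with an allene as the final acceptor, is new. Stereocontrol: both C1 epimers of 10 give the same planar radical, which can reach C5 only on the ring face that carries the prenyl group of C7, so C7 fixes C1; C5 is set by the chair-like 5-exo transition state that turns the (CH3)2C end away from the C8–C10 bridge (exo), and only this exo radical can reach C3, the endo epimer being expected to end as a tertiary chloride. The step needs 5-exo closure at C5 in preference to 6-endo closure at C4 (secured by the trisubstituted prenyl alkene, whose less substituted carbon is C5) and carbon–carbon bond formation ahead of chlorine return (secured by the two intramolecular closures and the low stationary concentration of the divalent copper chloride complex).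

Step 6
Reactants: 12 (1S,5S,7S)-8-hydroxy-3-(2-hydroxypropan-2-yl)-4,4,7-trimethyl-9-[(2R)-2-methylbutanoyl]tricyclo[5.3.1.0^{1,5}]undeca-2,8-diene-10,11-dione
Product: 13 (1S,3S,5S,7S)-8-hydroxy-3-(2-hydroxypropan-2-yl)-4,4,7-trimethyl-9-[(2R)-2-methylbutanoyl]tricyclo[5.3.1.0^{1,5}]undec-8-ene-10,11-dione
Conditions: H2 (4 atm), 5% Rh/Al2O3, EtOAc, rt
Reagents that add atoms: none
Why: Heterogeneous catalytic hydrogenation should add H2 syn to the trisubstituted C2=C3 bond from the open ring-B face opposite the C11 carbonyl bridge (the convex face of the cis-fused rings A and B), which puts H at C3 anti to that bridge and the hydroxyisopropyl group syn to it as in the target, Rh/Al2O3 being chosen to spare the tertiary allylic C–O bond.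

**Compound list**

1 | 2-methylbenzene-1,3,5-triol (2-methylphloroglucinol) | Cc1c(O)cc(O)cc1O | starting material
2 | (2R)-2-methylbutanoic acid | CC[C@@H](C)C(O)=O | starting material
3 | (2R)-2-methylbutanoyl chloride | CC[C@@H](C)C(Cl)=O | intermediate
4 | (2R)-2-methyl-1-(2,4,6-trihydroxy-3-methylphenyl)butan-1-one | CC[C@@H](C)C(=O)c1c(O)cc(O)c(C)c1O | intermediate
5 | (2R)-1-(3-chloro-2,4,6-trihydroxy-5-methylphenyl)-2-methylbutan-1-one | CC[C@@H](C)C(=O)c1c(O)c(Cl)c(O)c(C)c1O | intermediate
6 | 3-methylbut-2-en-1-yl acetate (prenyl acetate) | CC(C)=CCOC(C)=O | starting material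
7 | (6R)-4-chloro-3,5-dihydroxy-6-methyl-6-(3-methylbut-2-en-1-yl)-2-[(2R)-2-methylbutanoyl]cyclohexa-2,4-dien-1-one | CC[C@@H](C)C(=O)C1=C(O)C(Cl)=C(O)[C@@](C)(CC=C(C)C)C1=O | intermediate
8 | 3-chloro-3-methylbut-1-yne | CC(C)(Cl)C#C | starting material
9 | (6R)-4-chloro-3-hydroxy-6-methyl-6-(3-methylbut-2-en-1-yl)-2-[(2R)-2-methylbutanoyl]-5-[(2-methylbut-3-yn-2-yl)oxy]cyclohexa-2,4-dien-1-one | CC[C@@H](C)C(=O)C1=C(O)C(Cl)=C(OC(C)(C)C#C)[C@@](C)(CC=C(C)C)C1=O | intermediate
10 | (6S)-4-chloro-3-hydroxy-6-methyl-6-(3-methylbut-2-en-1-yl)-4-(3-methylbuta-1,2-dien-1-yl)-2-[(2R)-2-methylbutanoyl]cyclohex-2-ene-1,5-dione (both C4 epimers) | CC[C@@H](C)C(=O)C1=C(O)C(Cl)(C=C=C(C)C)C(=O)[C@@](C)(CC=C(C)C)C1=O | intermediate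
11 | (1S,5S,7S)-3-(2-chloropropan-2-yl)-8-hydroxy-4,4,7-trimethyl-9-[(2R)-2-methylbutanoyl]tricyclo[5.3.1.0^{1,5}]undeca-2,8-diene-10,11-dione | CC[C@@H](C)C(=O)C1=C(O)[C@]2(C)C[C@H]3C(C)(C)C(C(C)(C)Cl)=C[C@@]3(C1=O)C2=O | intermediate
12 | (1S,5S,7S)-8-hydroxy-3-(2-hydroxypropan-2-yl)-4,4,7-trimethyl-9-[(2R)-2-methylbutanoyl]tricyclo[5.3.1.0^{1,5}]undeca-2,8-diene-10,11-dione | CC[C@@H](C)C(=O)C1=C(O)[C@]2(C)C[C@H]3C(C)(C)C(C(C)(C)O)=C[C@@]3(C1=O)C2=O | intermediate
13 | (1S,3S,5S,7S)-8-hydroxy-3-(2-hydroxypropan-2-yl)-4,4,7-trimethyl-9-[(2R)-2-methylbutanoyl]tricyclo[5.3.1.0^{1,5}]undec-8-ene-10,11-dione | CC[C@@H](C)C(=O)C1=C(O)[C@]2(C)C[C@H]3C(C)(C)[C@@H](C(C)(C)O)C[C@@]3(C1=O)C2=O | target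

**Step count**

Total steps: 6. Longest linear sequence: 6 steps (from 1 or 2 to 13).

**Steps most likely to fail**

Step 5 (new method). The risks are return of chlorine to the C1 or C4 radical before the ring closures, chlorine capture at the allenyl end of the delocalised C1 radical, copper-promoted oxacyclisation of the allenyl ketone 10, and loss of HCl from the allylic chloride 11 at 100 °C. The fallback uses known chemistry, sets out from 4 and comes back at 13. C-prenylation of 4 at its free ring carbon (prenyl bromide, aqueous KOH, 0 °C) would give (2R)-2-methyl-1-[2,4,6-trihydroxy-3-methyl-5-(3-methylbut-2-en-1-yl)phenyl]butan-1-one F1. Dearomative prenylation at the methyl-bearing carbon under the conditions of step 3 would give (6R)-3,5-dihydroxy-6-methyl-4,6-bis(3-methylbut-2-en-1-yl)-2-[(2R)-2-methylbutanoyl]cyclohexa-2,4-dien-1-one F2. Oxidative radical bicyclisation with Mn(OAc)3·2H2O and catalytic Cu(OAc)2·H2O in AcOH (two 5-exo closures, then oxidative loss of a proton) would give (1S,3R,5S,7S)-8-hydroxy-4,4,7-trimethyl-9-[(2R)-2-methylbutanoyl]-3-(prop-1-en-2-yl)tricyclo[5.3.1.0^{1,5}]undec-8-ene-10,11-dione F3 beside its C3 epimer, which would have to be removed by chromatography. Mukaiyama hydration of F3 (Co(acac)2, PhSiH3, O2, iPrOH) would then give 13.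

Step 3. The risks are alkylation at oxygen or at the chlorine-bearing carbon, a second prenylation, and poor discrimination of the two faces of the planar nucleophile. The fallback sets out from 5 and comes back at 7. It replaces the π-allyl chemistry by ion-pair alkylation under chiral phase-transfer catalysis (prenyl bromide, CsOH·H2O, a cinchonine- or cinchonidine-derived N-(9-anthracenylmethyl)ammonium bromide, using the pseudoenantiomer that gives the (R) quaternary centre, toluene/CHCl3, −40 °C), which would give 7 directly; this fallback makes no new compound (F0).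

Step 4. The risks are alkylation at the hydrogen-bonded hydroxyl or at carbon, and early rearrangement of the ether. The fallback sets out from 7 and comes back at 13. Tsuji–Trost C-prenylation of 7 at the chlorine-bearing carbon with zerovalent palladium (6, Pd(PPh3)4, Et3N, THF) would give (6S)-4-chloro-3-hydroxy-6-methyl-4,6-bis(3-methylbut-2-en-1-yl)-2-[(2R)-2-methylbutanoyl]cyclohex-2-ene-1,5-dione F4 as both C4 epimers. CuCl/2,2′-bipyridine atom-transfer radical bicyclisation (two 5-exo closures onto the prenyl groups, chlorine return at the carbinol carbon) would give (1S,3S,5S,7S)-3-(2-chloropropan-2-yl)-8-hydroxy-4,4,7-trimethyl-9-[(2R)-2-methylbutanoyl]tricyclo[5.3.1.0^{1,5}]undec-8-ene-10,11-dione F5. Solvolysis (NaHCO3, aqueous acetone) would give 13 without the hydrogenation step; C3 is then set in the radical closure, so its epimer would have to be separated.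

Further compounds
F1 | step 5 | (2R)-2-methyl-1-[2,4,6-trihydroxy-3-methyl-5-(3-methylbut-2-en-1-yl)phenyl]butan-1-one | CC[C@@H](C)C(=O)c1c(O)c(CC=C(C)C)c(O)c(C)c1O
F2 | step 5 | (6R)-3,5-dihydroxy-6-methyl-4,6-bis(3-methylbut-2-en-1-yl)-2-[(2R)-2-methylbutanoyl]cyclohexa-2,4-dien-1-one | CC[C@@H](C)C(=O)C1=C(O)C(CC=C(C)C)=C(O)[C@@](C)(CC=C(C)C)C1=O
F3 | step 5 | (1S,3R,5S,7S)-8-hydroxy-4,4,7-trimethyl-9-[(2R)-2-methylbutanoyl]-3-(prop-1-en-2-yl)tricyclo[5.3.1.0^{1,5}]undec-8-ene-10,11-dione | CC[C@@H](C)C(=O)C1=C(O)[C@]2(C)C[C@H]3C(C)(C)[C@@H](C(C)=C)C[C@@]3(C1=O)C2=O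
F0 | step 3 | none | none
F4 | step 4 | (6S)-4-chloro-3-hydroxy-6-methyl-4,6-bis(3-methylbut-2-en-1-yl)-2-[(2R)-2-methylbutanoyl]cyclohex-2-ene-1,5-dione (both C4 epimers) | CC[C@@H](C)C(=O)C1=C(O)C(Cl)(CC=C(C)C)C(=O)[C@@](C)(CC=C(C)C)C1=O
F5 | step 4 | (1S,3S,5S,7S)-3-(2-chloropropan-2-yl)-8-hydroxy-4,4,7-trimethyl-9-[(2R)-2-methylbutanoyl]tricyclo[5.3.1.0^{1,5}]undec-8-ene-10,11-dione | CC[C@@H](C)C(=O)C1=C(O)[C@]2(C)C[C@H]3C(C)(C)[C@@H](C(C)(C)Cl)C[C@@]3(C1=O)C2=O
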